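Ring C is disconnected between carbons a and f. Of its five contiguous oxygens, those on c, d, e and f map onto the four carbons of dimethyl squarate, the oxygen on a is the phenolic oxygen of the AB dimer, and b is the lone CH. Heating a racemic 4-methoxy-4-[(Z)-2-(AB-aryloxy)vinyl]-2,3-dimethoxycyclobutenone opens it to a dienylketene whose 6π closure forms the a–f bond, builds ring C and leaves only the f hydroxyl free. This phenol is joined by copper catalysis to a DEFG iodide, whose ring E comes from the same ring expansion on 2,6-dimethoxyphenol, and all eighteen methyl ethers are cleaved last.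

Key step: step 8

Remark: rings are lettered A to G from the 2,4,6-trihydroxyphenyl end; in rings B, D and F position 1 carries the oxygen towards ring A and position 4 the oxygen towards ring G; ring C atoms are a (carbon on the ring B oxygen), b (CH), c, d, e (hydroxylated carbons) and f (carbon on the ring D oxygen).

Remark: the vinyl ether is carried as the Z isomer, made by cis-hydrogenation of an alkynyl adduct, because an (E)-2-aryloxyvinyllithium holds lithium anti to the aryloxy group and is expected to fragment to acetylene and aryloxide; both alkene isomers lead to the same phenol.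

Remark: compounds 12–14, 16, 21–23 and 25 are racemic (one enantiomer drawn where a descriptor is given); their stereocentres vanish on aromatisation and the target has none.

Step 1
Reactants: 1 2,4,6-trimethoxybenzaldehyde
Product: 3 2,4,6-trimethoxyphenol, via 2,4,6-trimethoxyphenyl formate 2 (not isolated)
Conditions: 30% H2O2, H2SO4 (cat.), MeOH, rt
Reagents that add atoms: hydrogen peroxide, OO
Why: Acid-catalysed Dakin oxidation, in which the electron-rich aryl group migrates from carbon to oxygen in the hydroperoxide adduct and the formate 2 is methanolysed in the same flask.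

Step 2
Reactants: 4 4-bromo-2,6-dimethoxyphenol
Product: 5 2-(benzyloxy)-5-bromo-1,3-dimethoxybenzene
Conditions: BnBr, K2CO3, DMF, rt
Reagents that add atoms: benzyl bromide, BrCc1ccccc1
Why: Williamson ether synthesis; the benzyl ether masks the ring B hydroxyl during the copper coupling and can later be removed by hydrogenolysis without touching methyl ethers.

Step 3
Reactants: 3 2,4,6-trimethoxyphenol; 5 2-(benzyloxy)-5-bromo-1,3-dimethoxybenzene
Product: 6 2-(benzyloxy)-1,3-dimethoxy-5-(2,4,6-trimethoxyphenoxy)benzene (AB benzyl ether)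
Conditions: CuI (10 mol %), picolinic acid (20 mol %), K3PO4, DMSO, 90 °C, Ar
Reagents that add atoms: none
Why: Ullmann diaryl ether coupling with the CuI/picolinic acid system, which is known to join di-ortho-substituted phenols to electron-rich aryl bromides; the bromide of 5 has no ortho substituent.

Step 4
Reactants: 6 AB benzyl ether
Product: 7 2,6-dimethoxy-4-(2,4,6-trimethoxyphenoxy)phenol (AB phenol)
Conditions: H2 (1 atm), Pd/C, EtOAc–MeOH, rt
Reagents that add atoms: none
Why: Catalytic hydrogenolysis of the benzyl ether; diaryl ether and aryl methyl ether bonds are inert to Pd/C and hydrogen at room temperature.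

Step 5
Reactants: 7 AB phenol; 8 trichloroethylene
Product: 9 2-{[(E)-1,2-dichloroethenyl]oxy}-1,3-dimethoxy-5-(2,4,6-trimethoxyphenoxy)benzene (AB dichlorovinyl ether)
Conditions: K2CO3, DMF, 70 °C, Ar
Reagents that add atoms: none
Why: First stage of the trichloroethylene route to ynol ethers: carbonate generates dichloroacetylene from 8 and the phenoxide adds to it in anti fashion, which gives the E dichlorovinyl ether.

Step 6
Reactants: 9 AB dichlorovinyl ether; 10 dimethyl squarate
Product: 13 4-{[2,6-dimethoxy-4-(2,4,6-trimethoxyphenoxy)phenoxy]ethynyl}-2,3,4-trimethoxycyclobut-2-en-1-one (racemic), via lithium aryloxyacetylide 11 (not isolated), via lithium alkoxide adduct 12 (not isolated)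
Conditions: n-BuLi (2.05 equiv), THF, −78 to −40 °C; cannulate into 10 (1.2 equiv), THF, −78 °C; MeOTf, −78 to −20 °C; aq NaHCO3; Et3N-deactivated silica
Reagents that add atoms: methyl trifluoromethanesulfonate, COS(=O)(=O)C(F)(F)F
Why: Second stage of the trichloroethylene route (deprotonation, loss of LiCl, chlorine–lithium exchange) gives acetylide 11, which undergoes 1,2-addition to one squarate carbonyl as other alkynyllithiums do, and alkoxide 12 is O-methylated in situ; the new quaternary centre forms as a racemate and is destroyed in step 8.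

Step 7
Reactants: 13 alkynyl cyclobutenone
Product: 14 4-{(Z)-2-[2,6-dimethoxy-4-(2,4,6-trimethoxyphenoxy)phenoxy]ethenyl}-2,3,4-trimethoxycyclobut-2-en-1-one (racemic)
Conditions: H2 (1 atm), Pd/CaCO3 poisoned with Pb(OAc)2 (Lindlar catalyst), quinoline, EtOAc, rt
Reagents that add atoms: none
Why: Lindlar semi-hydrogenation delivers both hydrogens to one face of the ynol ether triple bond and so sets the Z enol ether; the tetrasubstituted dimethoxy alkene and the ketone are not reduced by the poisoned catalyst.

Step 8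
Reactants: 14 (Z)-aryloxyvinyl cyclobutenone
Product: 17 6-[2,6-dimethoxy-4-(2,4,6-trimethoxyphenoxy)phenoxy]-2,3,4-trimethoxyphenol (ABC phenol with free f hydroxyl), via dienylketene 15 (not isolated), via cyclohexadienone 16 (not isolated)
Conditions: toluene (0.01 M, degassed), 110 °C, Ar
Reagents that add atoms: none
Why: Heat opens cyclobutenone 14 by conrotatory 4π electrocyclic ring opening to dienylketene 15; disrotatory 6π electrocyclisation then joins the ketene carbon (future f) to the oxygen-bearing vinyl carbon (future a) to give dienone 16, and enolisation of the hydrogen on a aromatises ring C to phenol 17. The closest known reaction is the Moore rearrangement of 4-alkenyl-4-alkoxycyclobutenones made from squarate esters, which gives polyoxygenated phenols. Ring C is closed in the thermal 6π electrocyclic mode and no stereocentre survives, because the only sp3 carbon formed (a in 16) is lost on tautomerisation. The step needs torquoselectivity that turns the vinyl group inward, cis to the ketene, and the donor methoxy group on the carbinol carbon secures it by rotating outward. The Z aryloxy group lies inside the closing terminus, but the sp-hybridised ketene carbon has no inside substituent to clash with, so closure should still be feasible. Because the oxygen on c was methylated before thermolysis, only the oxygen on f appears as a free hydroxyl.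

Step 9
Reactants: 18 2,6-dimethoxyphenol; 8 trichloroethylene
Product: 19 2-{[(E)-1,2-dichloroethenyl]oxy}-1,3-dimethoxybenzene
Conditions: K2CO3, DMF, 70 °C, Ar
Reagents that add atoms: none
Why: Same anti addition of a phenoxide to in situ dichloroacetylene as in step 5, giving the E dichlorovinyl ether.

Step 10
Reactants: 19 dichlorovinyl ether of ring D; 10 dimethyl squarate
Product: 22 4-[(2,6-dimethoxyphenoxy)ethynyl]-2,3,4-trimethoxycyclobut-2-en-1-one (racemic), via lithium aryloxyacetylide 20 (not isolated), via lithium alkoxide adduct 21 (not isolated)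
Conditions: n-BuLi (2.05 equiv), THF, −78 to −40 °C; cannulate into 10 (1.2 equiv), THF, −78 °C; MeOTf, −78 to −20 °C; aq NaHCO3
Reagents that add atoms: methyl trifluoromethanesulfonate, COS(=O)(=O)C(F)(F)F
Why: Same acetylide formation, 1,2-addition to the squarate and in situ O-methylation as in step 6; the quaternary centre is racemic and is destroyed in step 12.

Step 11
Reactants: 22 alkynyl cyclobutenone of ring D
Product: 23 4-[(Z)-2-(2,6-dimethoxyphenoxy)ethenyl]-2,3,4-trimethoxycyclobut-2-en-1-one (racemic)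
Conditions: H2 (1 atm), Pd/CaCO3 poisoned with Pb(OAc)2 (Lindlar catalyst), quinoline, EtOAc, rt
Reagents that add atoms: none
Why: Lindlar semi-hydrogenation with syn delivery of hydrogen, which sets the Z enol ether as in step 7.

Step 12
Reactants: 23 (Z)-aryloxyvinyl cyclobutenone of ring D
Product: 26 6-(2,6-dimethoxyphenoxy)-2,3,4-trimethoxyphenol (DE phenol), via dienylketene 24 (not isolated), via cyclohexadienone 25 (not isolated)
Conditions: toluene (0.01 M, degassed), 110 °C, Ar
Reagents that add atoms: none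
Why: Moore rearrangement as in step 8 (4π opening, 6π closure, tautomerisation), here building ring E on the simplest aryl ether, so the sequence can be proved on cheap material before it is applied to 7.

Step 13
Reactants: 4 4-bromo-2,6-dimethoxyphenol; 27 (3,4,5-trimethoxyphenyl)boronic acid
Product: 28 5-bromo-1,3-dimethoxy-2-(3,4,5-trimethoxyphenoxy)benzene (FG bromide)
Conditions: Cu(OAc)2 (1 equiv, reoxidised by air), pyridine, 4 Å MS, CH2Cl2, air, rt
Reagents that add atoms: none
Why: Chan–Lam oxidative etherification, which accepts ortho-disubstituted phenols and electron-rich boronic acids at room temperature and leaves the aryl bromide untouched.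

Step 14
Reactants: 26 DE phenol; 28 FG bromide
Product: 29 1-(2,6-dimethoxyphenoxy)-2-[3,5-dimethoxy-4-(3,4,5-trimethoxyphenoxy)phenoxy]-3,4,5-trimethoxybenzene (DEFG tetramer)
Conditions: CuI (10 mol %), picolinic acid (20 mol %), K3PO4, DMSO, 90 °C, Ar
Reagents that add atoms: none
Why: Ullmann diaryl ether coupling as in step 3; phenol 26 is the only nucleophile and the unhindered bromide of 28 the only electrophile.

Step 15
Reactants: 29 DEFG tetramer
Product: 31 1-(4-iodo-2,6-dimethoxyphenoxy)-2-[3,5-dimethoxy-4-(3,4,5-trimethoxyphenoxy)phenoxy]-3,4,5-trimethoxybenzene (DEFG iodide), via DEFG pinacol boronate 30 (not isolated)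
Conditions: [Ir(OMe)(cod)]2 (2.5 mol %), 4,4'-di-tert-butyl-2,2'-bipyridine, B2pin2 (1.0 equiv), THF, 80 °C; evaporate; CuI (10 mol %), 1,10-phenanthroline, KI, THF–MeOH–H2O, air, 80 °C
Reagents that add atoms: potassium iodide, [K+].[I-]
Why: Iridium-catalysed C–H borylation is governed by sterics and D1–H is the only C–H of 29 without an ortho substituent, and copper-catalysed iododeboronation of boronate 30 (a Chan–Lam-type process with iodide) puts iodine on the same carbon without an electrophilic iodinating agent that would attack ring E.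

Step 16
Reactants: 17 ABC phenol; 31 DEFG iodide
Product: 32 octadeca-O-methyl ether of the target (permethylated heptamer)
Conditions: CuI (20 mol %), picolinic acid (40 mol %), K3PO4, DMSO, 90 °C, Ar
Reagents that add atoms: none
Why: Ullmann diaryl ether coupling of a di-ortho-substituted phenol with an unhindered aryl iodide, the bond type already made in steps 3 and 14, here forming the ether between carbon f of ring C and D1.

Step 17
Reactants: 32 permethylated heptamer
Product: 33 CNP0292517.0 (target)
Conditions: BBr3 (excess), CH2Cl2, −78 °C to rt; MeOH then H2O, Ar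
Reagents that add atoms: none
Why: Lewis acid cleavage of aryl methyl ethers, in which BBr3 coordinates each methoxy oxygen and bromide attacks the methyl group, whereas diaryl ether bonds resist these conditions.

Compound list

1 | 2,4,6-trimethoxybenzaldehyde | COc1cc(OC)c(C=O)c(OC)c1 | starting material
2 | 2,4,6-trimethoxyphenyl formate | COc1cc(OC)c(OC=O)c(OC)c1 | intermediate
3 | 2,4,6-trimethoxyphenol | COc1cc(OC)c(O)c(OC)c1 | intermediate
4 | 4-bromo-2,6-dimethoxyphenol | COc1cc(Br)cc(OC)c1O | starting material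
5 | 2-(benzyloxy)-5-bromo-1,3-dimethoxybenzene | COc1cc(Br)cc(OC)c1OCc1ccccc1 | intermediate
6 | 2-(benzyloxy)-1,3-dimethoxy-5-(2,4,6-trimethoxyphenoxy)benzene | COc1cc(OC)c(Oc2cc(OC)c(OCc3ccccc3)c(OC)c2)c(OC)c1 | intermediate
7 | 2,6-dimethoxy-4-(2,4,6-trimethoxyphenoxy)phenol (AB phenol) | COc1cc(OC)c(Oc2cc(OC)c(O)c(OC)c2)c(OC)c1 | intermediate
8 | trichloroethylene | ClC=C(Cl)Cl | starting material
9 | 2-{[(E)-1,2-dichloroethenyl]oxy}-1,3-dimethoxy-5-(2,4,6-trimethoxyphenoxy)benzene | Cl/C=C(/Cl)Oc1c(OC)cc(Oc2c(OC)cc(OC)cc2OC)cc1OC | intermediate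
10 | dimethyl squarate (3,4-dimethoxycyclobut-3-ene-1,2-dione) | COC1=C(OC)C(=O)C1=O | starting material
11 | lithium [2,6-dimethoxy-4-(2,4,6-trimethoxyphenoxy)phenoxy]ethynide | [Li]C#COc1c(OC)cc(Oc2c(OC)cc(OC)cc2OC)cc1OC | intermediate
12 | lithium alkoxide of 4-hydroxy-4-(AB-aryloxyethynyl)-2,3-dimethoxycyclobut-2-en-1-one (racemic, one enantiomer drawn) | COC1=C(OC)[C@]([O-])(C#COc2c(OC)cc(Oc3c(OC)cc(OC)cc3OC)cc2OC)C1=O.[Li+] | intermediate
13 | 4-{[2,6-dimethoxy-4-(2,4,6-trimethoxyphenoxy)phenoxy]ethynyl}-2,3,4-trimethoxycyclobut-2-en-1-one (racemic, one enantiomer drawn) | COC1=C(OC)[C@](OC)(C#COc2c(OC)cc(Oc3c(OC)cc(OC)cc3OC)cc2OC)C1=O | intermediate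
14 | 4-{(Z)-2-[2,6-dimethoxy-4-(2,4,6-trimethoxyphenoxy)phenoxy]ethenyl}-2,3,4-trimethoxycyclobut-2-en-1-one (racemic, one enantiomer drawn; precursor of the key step) | COC1=C(OC)[C@](OC)(/C=C\Oc2c(OC)cc(Oc3c(OC)cc(OC)cc3OC)cc2OC)C1=O | intermediate
15 | (3Z,5Z)-6-[2,6-dimethoxy-4-(2,4,6-trimethoxyphenoxy)phenoxy]-2,3,4-trimethoxyhexa-1,3,5-trien-1-one (dienylketene) | O=C=C(OC)/C(OC)=C(OC)\C=C/Oc1c(OC)cc(Oc2c(OC)cc(OC)cc2OC)cc1OC | intermediate
16 | 6-[2,6-dimethoxy-4-(2,4,6-trimethoxyphenoxy)phenoxy]-2,3,4-trimethoxycyclohexa-2,4-dien-1-one (racemic) | O=C1C(OC)=C(OC)C(OC)=CC1Oc1c(OC)cc(Oc2c(OC)cc(OC)cc2OC)cc1OC | intermediate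
17 | 6-[2,6-dimethoxy-4-(2,4,6-trimethoxyphenoxy)phenoxy]-2,3,4-trimethoxyphenol (ABC phenol, free f hydroxyl) | COc1cc(OC)c(Oc2cc(OC)c(Oc3cc(OC)c(OC)c(OC)c3O)c(OC)c2)c(OC)c1 | intermediate
18 | 2,6-dimethoxyphenol | COc1cccc(OC)c1O | starting material
19 | 2-{[(E)-1,2-dichloroethenyl]oxy}-1,3-dimethoxybenzene | Cl/C=C(/Cl)Oc1c(OC)cccc1OC | intermediate
20 | lithium (2,6-dimethoxyphenoxy)ethynide | [Li]C#COc1c(OC)cccc1OC | intermediate
21 | lithium alkoxide of 4-[(2,6-dimethoxyphenoxy)ethynyl]-4-hydroxy-2,3-dimethoxycyclobut-2-en-1-one (racemic, one enantiomer drawn) | COC1=C(OC)[C@]([O-])(C#COc2c(OC)cccc2OC)C1=O.[Li+] | intermediate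
22 | 4-[(2,6-dimethoxyphenoxy)ethynyl]-2,3,4-trimethoxycyclobut-2-en-1-one (racemic, one enantiomer drawn) | COC1=C(OC)[C@](OC)(C#COc2c(OC)cccc2OC)C1=O | intermediate
23 | 4-[(Z)-2-(2,6-dimethoxyphenoxy)ethenyl]-2,3,4-trimethoxycyclobut-2-en-1-one (racemic, one enantiomer drawn) | COC1=C(OC)[C@](OC)(/C=C\Oc2c(OC)cccc2OC)C1=O | intermediate
24 | (3Z,5Z)-6-(2,6-dimethoxyphenoxy)-2,3,4-trimethoxyhexa-1,3,5-trien-1-one (dienylketene) | O=C=C(OC)/C(OC)=C(OC)\C=C/Oc1c(OC)cccc1OC | intermediate
25 | 6-(2,6-dimethoxyphenoxy)-2,3,4-trimethoxycyclohexa-2,4-dien-1-one (racemic) | O=C1C(OC)=C(OC)C(OC)=CC1Oc1c(OC)cccc1OC | intermediate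
26 | 6-(2,6-dimethoxyphenoxy)-2,3,4-trimethoxyphenol (DE phenol) | COc1cccc(OC)c1Oc1cc(OC)c(OC)c(OC)c1O | intermediate
27 | (3,4,5-trimethoxyphenyl)boronic acid | COc1cc(B(O)O)cc(OC)c1OC | starting material
28 | 5-bromo-1,3-dimethoxy-2-(3,4,5-trimethoxyphenoxy)benzene (FG bromide) | COc1cc(Br)cc(OC)c1Oc1cc(OC)c(OC)c(OC)c1 | intermediate
29 | 1-(2,6-dimethoxyphenoxy)-2-[3,5-dimethoxy-4-(3,4,5-trimethoxyphenoxy)phenoxy]-3,4,5-trimethoxybenzene (DEFG tetramer) | COc1cccc(OC)c1Oc1cc(OC)c(OC)c(OC)c1Oc1cc(OC)c(Oc2cc(OC)c(OC)c(OC)c2)c(OC)c1 | intermediate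
30 | DEFG tetramer carrying a 4,4,5,5-tetramethyl-1,3,2-dioxaborolan-2-yl group at D1 | COc1cc(B2OC(C)(C)C(C)(C)O2)cc(OC)c1Oc1cc(OC)c(OC)c(OC)c1Oc1cc(OC)c(Oc2cc(OC)c(OC)c(OC)c2)c(OC)c1 | intermediate
31 | 1-(4-iodo-2,6-dimethoxyphenoxy)-2-[3,5-dimethoxy-4-(3,4,5-trimethoxyphenoxy)phenoxy]-3,4,5-trimethoxybenzene (DEFG iodide) | COc1cc(I)cc(OC)c1Oc1cc(OC)c(OC)c(OC)c1Oc1cc(OC)c(Oc2cc(OC)c(OC)c(OC)c2)c(OC)c1 | intermediate
32 | octadeca-O-methyl ether of the target (rings A–G linked as in the target, every hydroxyl as OMe) | COc1cc(OC)c(Oc2cc(OC)c(Oc3cc(OC)c(OC)c(OC)c3Oc3cc(OC)c(Oc4cc(OC)c(OC)c(OC)c4Oc4cc(OC)c(Oc5cc(OC)c(OC)c(OC)c5)c(OC)c4)c(OC)c3)c(OC)c2)c(OC)c1 | intermediate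
33 | CNP0292517.0 | Oc1cc(O)c(Oc2cc(O)c(Oc3cc(O)c(O)c(O)c3Oc3cc(O)c(Oc4cc(O)c(O)c(O)c4Oc4cc(O)c(Oc5cc(O)c(O)c(O)c5)c(O)c4)c(O)c3)c(O)c2)c(O)c1 | target

Total step count: 17.
Longest linear sequence: 9 steps (step 1 or 2, then 3, 4, 5, 6, 7, 8, 16, 17).

Steps most likely to fail

Step 8 (and its twin, step 12). The 6π closure could be slowed by the aryloxy group that sits on the inside of the closing terminus. The dienylketene would then be lost to dimerisation or to acylation of the phenol already formed. The fallback supplies the E vinyl ether without any 2-aryloxyvinyl metal; it sets out from 10 and 7 and comes back at 17. Tin–lithium exchange of commercial (E)-1,2-bis(tributylstannyl)ethene (n-BuLi, THF, −78 °C) should give (E)-2-(tributylstannyl)ethenyllithium F1, which has no β-leaving oxygen. Addition to 10 should give the lithium alkoxide F2, and methylation in situ with MeOTf the stannylvinyl cyclobutenone F3. Iododestannylation (I2, CH2Cl2, 0 °C) should proceed with retention to the (E)-iodovinyl cyclobutenone F4. Copper-catalysed O-vinylation of phenol 7 (CuI, N,N-dimethylglycine, Cs2CO3, dioxane, 60 °C) should then give the E isomer of 14, F5. Thermolysis as in step 8 should pass through the (3Z,5E)-dienylketene F6, with the aryloxy group outside the closing triene, and through dienone 16 to 17.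

Step 15. Iodine formed in the aerobic copper/iodide stage could iodinate ring E at its free position b, or the boronate could be protodeboronated. The fallback sets out from 30 and 17 and comes back at 32. The sequence would be stopped after the borylation stage and boronate 30 isolated. It would then be joined directly to phenol 17 by Chan–Lam etherification (Cu(OAc)2, pyridine, B(OH)3, MeCN, 4 Å MS, air), so that no aryl iodide and no separate Ullmann step are needed. This fallback makes no new compound (F0).

Step 17. Some of the eighteen methyl ethers could remain uncleaved, and the pyrogallol-type rings could oxidise in air during isolation of the free polyphenol. The fallback sets out from 32 and comes back at 33. After treatment with BBr3 as before, the crude product would be acetylated directly (Ac2O, pyridine, DMAP) to the octadecaacetate F7. This derivative is air-stable and can be chromatographed on silica, so incompletely cleaved material can be separated and returned to the cleavage. Acid-catalysed methanolysis of F7 under argon (HCl in MeOH, rt) should then release 33.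

Further compounds

F1 | step 8 | (E)-2-(tributylstannyl)ethenyllithium | [Li]/C=C/[Sn](CCCC)(CCCC)CCCC
F2 | step 8 | lithium alkoxide of 4-hydroxy-2,3-dimethoxy-4-[(E)-2-(tributylstannyl)ethenyl]cyclobut-2-en-1-one (racemic, one enantiomer drawn) | COC1=C(OC)[C@]([O-])(/C=C/[Sn](CCCC)(CCCC)CCCC)C1=O.[Li+]
F3 | step 8 | 2,3,4-trimethoxy-4-[(E)-2-(tributylstannyl)ethenyl]cyclobut-2-en-1-one (racemic, one enantiomer drawn) | COC1=C(OC)[C@](OC)(/C=C/[Sn](CCCC)(CCCC)CCCC)C1=O
F4 | step 8 | 4-[(E)-2-iodoethenyl]-2,3,4-trimethoxycyclobut-2-en-1-one (racemic, one enantiomer drawn) | COC1=C(OC)[C@](OC)(/C=C/I)C1=O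
F5 | step 8 | 4-{(E)-2-[2,6-dimethoxy-4-(2,4,6-trimethoxyphenoxy)phenoxy]ethenyl}-2,3,4-trimethoxycyclobut-2-en-1-one (racemic, one enantiomer drawn) | COC1=C(OC)[C@](OC)(/C=C/Oc2c(OC)cc(Oc3c(OC)cc(OC)cc3OC)cc2OC)C1=O
F6 | step 8 | (3Z,5E)-6-[2,6-dimethoxy-4-(2,4,6-trimethoxyphenoxy)phenoxy]-2,3,4-trimethoxyhexa-1,3,5-trien-1-one | O=C=C(OC)/C(OC)=C(OC)\C=C\Oc1c(OC)cc(Oc2c(OC)cc(OC)cc2OC)cc1OC
F0 | step 15 | none | none
F7 | step 17 | octadecaacetate of 33 | CC(=O)Oc1cc(OC(C)=O)c(Oc2cc(OC(C)=O)c(Oc3cc(OC(C)=O)c(OC(C)=O)c(OC(C)=O)c3Oc3cc(OC(C)=O)c(Oc4cc(OC(C)=O)c(OC(C)=O)c(OC(C)=O)c4Oc4cc(OC(C)=O)c(Oc5cc(OC(C)=O)c(OC(C)=O)c(OC(C)=O)c5)c(OC(C)=O)c4)c(OC(C)=O)c3)c(OC(C)=O)c2)c(OC(C)=O)c1
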